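I chose theta over delta for target, and I got there by treating each earlier target curve as a dead start joined to a straight rise, all in fractions of the charge.

all flasks: gas 200 mM (held)

|  | substrate | other conformer | temperature | remark | time |
|---|---|---|---|---|---|
| north | 1.1 M | 0.50 M | 68 °C | run made earlier |  |
| north-east | 1.6 M | 0.50 M | 84 °C | run made earlier |  |
| south-east | 1.7 M | 0.50 M | 68 °C | run made earlier |  |
| theta | 2.0 M | 0.500 M | 90 °C |  | 80 min |
| delta | 1.2 M | 0.500 M | 60 °C |  | 80 min |

| north: time / min | north: target / % | north-east: time / min | north-east: target / % | south-east: time / min | south-east: target / % |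
|---|---|---|---|---|---|
| 40.0 | 1.0 | 15.0 | 0.7 | 40.0 | 1.2 |
| 80.0 | 4.5 | 30.0 | 1.1 | 80.0 | 4.8 |
| 150 | 13.7 | 50.0 | 3.7 | 150 | 14.6 |
| 180 | 17.4 | 60.0 | 7.2 | 180 | 17.7 |
| 240 | 22.9 | 80.0 | 13.2 | 240 | 24.1 |

(standard deviation of a reading: 0.3 percentage points)

- what was read earlier has a scatter of 0.3 percentage points, one standard deviation
- at the start none of the gas is in solution
- in a conversion other conformer counts as not yet reacted

* which of the two ends with the higher amount of target, in percent of the substrate and other conformer together charged ("neither" if they lie within 2 percentage points) (theta / delta / neither)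
* target at the end, in percent of the substrate and other conformer together charged, theta
* target at the end, in percent of the substrate and other conformer together charged, delta

1. The late end came first. The north run (at 68 °C) rose by 0.00129 min⁻¹ between 80.0 min and 180 min, and the north-east run (at 84 °C) rose by 0.00300 min⁻¹ between 60.0 min and 80.0 min.

2. To join the two ends I ran each line backwards, which gave 45.1 min for north and 36.0 min for north-east. This is the line-back time, the moment at which the straight part of a target curve, run backwards, meets zero (an induction period read from a curve), and in this reckoning target past it is the slope times the time elapsed since it.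

3. The north and south-east runs read 22.9 % and 24.1 % at 240 min from 1.1 M and 1.7 M of substrate, so I ignored the charge. Continuing the growth of the slope with temperature gave 0.00412 min⁻¹ for theta and 8.46 × 10⁻⁴ min⁻¹ for delta.

4. With the north-east line-back time, theta's line reached 18.1 % at 80 min. With the north line-back time, delta's reached 2.95 %.

5. The weak link was theta's straight line, since north slowed to 9.17 × 10⁻⁴ min⁻¹ after 180 min, less than 0.00129 min⁻¹. I bent theta's line in that proportion above north's 17.4 %, the reading from which that slower stretch started, and my committed number for theta became 17.9 %, with 2.95 % kept for delta.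

The forecast said theta, with 18 % for theta and 2.7 % for delta, reasoning that “the rate is about first order in the substrate and conformer pool”. My own numbers were 17.9 % for theta and 2.95 % for delta.

The flask gave theta, with theta at 13.4 % and delta at 2.54 %.

    substrate ⇌ other conformer (K = 0.140, k = 0.00162 min⁻¹, Ea = 109 kJ mol⁻¹, ΔH = −9.00 kJ mol⁻¹)
    substrate + reagent → target (k = 0.0863 L mol⁻¹ min⁻¹, Ea = 90.0 kJ mol⁻¹)
    reagent + other conformer → isomer of the product (k = 7.75 L mol⁻¹ min⁻¹, Ea = 46.0 kJ mol⁻¹)
    gas ⇌ reagent, rate k4*(csat - [reagent]) (kL = 0.0734 min⁻¹)
    (constants at 90 °C)

Theta's result and the line-back time of 36.0 min carried over from the north-east run gave theta a slope of 0.00304 min⁻¹, lower than the 0.00412 min⁻¹ I had reckoned. I laid this line out to the neighbouring flask, which is theta itself read at 3.0 h, and it reached 43.8 %. The neighbouring flask gave 41.0 %.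

(The earlier runs and the new flask were computed for an exercise; scatter was added.)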